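## Structural features

The target 11 is a 1H-indole: a benzene ring fused to a pyrrole ring through the shared C3a–C7a bond. It is flat, has no stereocentre, and carries a free N1–H and a free C2–H. It has three bromines, at C5 and C7 on the benzene ring and at C3 on the pyrrole ring. The two aryl C–Br bonds tolerate acid, base and heat, but not low-valent metals, organolithium reagents or radical and hydride reductants. The C3–Br bond is the fragile one, because 3-bromoindoles lose or shift bromine under acid, light and prolonged heating. The real difficulty is the 5,7-pattern: electrophilic bromination of an indole goes to C3 and then to C5/C6 mixtures and does not reach C7 cleanly, so these two bromines must arrive with the benzene ring. C3, by contrast, is the natural nucleophilic position and can take its bromine by direct substitution. The feature used by the key step is this: seen from C3a, the carbons C4 and C7a are the two ortho positions and C5 and C7 the two meta positions of an aryl group. Before N1–C7a exists that group is a 3,5-dibromophenyl ring with a mirror plane through C3a and C6, so bonding N1 to either ortho carbon gives the same 5,7-dibromoindole.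

## Logic of the disconnections

11 ⇒ 10. The C3–Br bond is cut first. It is the most sensitive bond, and C3 is the innate site of electrophilic attack, so it is best made last. This leaves 10, which carries only robust aryl bromides. The forward step must stop after one substitution at C3, leave C2 and N1 alone, and run cold and without acid.

10 ⇒ 9. A carboxyl group is added back at C2 (retro-protodecarboxylation, C2–C bond). The C2 acceptor is the handle that makes the azidoacrylate construction possible. The forward step must extrude CO2 without inserting into or reducing either C–Br bond, which argues for a mild catalytic method instead of a hot copper melt.

9 ⇒ 8. The acid is traced back to its methyl ester (acyl C–O bond). The ester is what the condensation chemistry delivers. The forward hydrolysis only has to avoid conditions harsh enough to attack the aryl bromides, which are not activated for substitution.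

8 ⇒ 6 (through 7). The N1–C7a bond is cut, which opens the pyrrole ring. This turns a bicyclic heteroaromatic into an acyclic azidoacrylate on a symmetric aryl group, and the regiochemical problem of the benzene ring disappears. The forward step needs the Z geometry, so that nitrogen lies on the aryl side. It also needs dilution, so that the closure outruns bimolecular loss of 7, and a metal-free nitrene source, so that the bromines are untouched.

6 ⇒ 3 + 4 (through 5). The acrylate C=C bond, which becomes C2–C3 of the indole, is cut. This splits the molecule into a C2–N1 two-carbon piece and an aromatic aldehyde that already holds both bromines in the right relation. The forward condensation must add 3 to 4 faster than base destroys 3, and must dehydrate 5 to the Z alkene.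

3 ⇒ 1 + 2. The C–N bond of the azide is cut. The forward displacement must go to completion, so that no alkylating agent is carried into the condensation, and 3 must be handled only in solution.

## Other disconnections considered

Alternative 1: The cut is through C7–C7a and C4–C3a, so the benzene ring itself is assembled. In the forward step 3,5-dibromo-2H-pyran-2-one A2 would act as the diene toward the enamide double bond of tert-butyl 2,3-dihydro-1H-pyrrole-1-carboxylate A3. Loss of CO2 from the bridged lactone would then give the cis-fused diene A1.
- In its favour: both bromines travel in A2, the expected polarity match (nucleophilic enamide β-carbon to C6 of the pyrone) places them at C5 and C7, the plan is convergent, and no azide is handled. On reagent hazard it is the better plan.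
- On bromine placement it is about equal in principle, though it rests on a kinetic regiochemical preference of an ambiphilic diene and not on symmetry.
- Against it: A1 is two oxidation levels below an indole. The carbocycle must be dehydrogenated across C3a/C7a and the five-membered ring across C2/C3.
- Against it: A1 holds an allylic C7a–N bond, so aromatisation by C–N cleavage to a ring-opened arylethyl carbamate should compete with the wanted dehydrogenation.
- Against it: two stereocentres are made only to be erased, the carbamate must come off, and C3 bromination is still needed.
- Step economy is worse: two dehydrogenations, a deprotection and the bromination follow A1, against three steps after the key step here, and A2 must be prepared first.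

Alternative 2: The cut is at N1–C2 together with C3–Br. In the forward step CuBr2 would activate the alkyne of 2,4-dibromo-6-((trimethylsilyl)ethynyl)aniline A5, nitrogen would close 5-endo-dig onto the silyl-bearing carbon, and the C3–copper bond would be turned into C3–Br to give A4. A5 would come from 2,4-dibromo-6-iodoaniline A6 by Sonogashira coupling.
- In its favour: it is the shortest plan (coupling, cyclisation, C2 desilylation), it needs no decarboxylation and no azide, and it makes the ring and the C3–Br bond in one operation. On step count it is the better plan.
- On bromine placement it is equal, because the pattern is bought with the aniline.
- Against it: the coupling must select C–I over two C–Br bonds under palladium catalysis, a chemoselectivity demand that the chosen route never faces.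
- Against it: the nitrogen of A5 is flanked by bromine and doubly deactivated, so it is a weak nucleophile for the closure.
- Against it: the silyl group sits on the carbon being attacked and may be lost by bromodesilylation, which would put a fourth bromine at C2.
- Against it: the last step must remove silicon from C2 of A4 next to the labile C3–Br bond. Acid-mediated ipso-protodesilylation is exactly the condition under which 3-bromoindoles degrade, so the sensitive bond is not formed last.
- Overall it is more step-economical but carries more chemoselectivity risk around the four carbon–halogen bonds.

Alternative 3: The cut is at C3a–C7a and C4–C5, so both rings are formed at once. In the forward step the tethered terminal alkyne of methyl but-3-yn-1-yl(4,6-dibromopyridazin-3-yl)carbamate A8 would add across C3 and C6 of the pyridazine, and loss of dinitrogen would give the indoline A7.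
- In its favour: two skeletal bonds and two rings come from one step, the tether fixes the regiochemistry, and there is no C2 carboxyl to remove. On bonds formed per step and on the absence of a decarboxylation it is the better plan.
- On certainty of bromine placement it is equal.
- Against it: pyridazines are reluctant azadienes, and an unactivated alkyne would be expected to need much higher temperatures than the azide thermolysis.
- Against it: A8 requires selective introduction of a disubstituted nitrogen at C3 of a polyhalopyridazine, where substitution at C4 is usually preferred, and the ring bromines are prone to displacement.
- Against it: A7 is an indoline carbamate that still needs carbamate cleavage, dehydrogenation to 10 and C3 bromination.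
- After the key step the count is the same as here (three steps), but the route to A8 should be longer and less predictable than the two steps to 6.
- Both key steps are thermal and driven by loss of N2. The chosen one runs at lower temperature on a substrate class that is well documented for halogenated aryl groups.

Key step: step 3

Remark on handling: compound 3 has too little carbon per azide nitrogen to be handled neat. It is assumed to be made only on the scale needed, kept below 30 °C as an assayed solution, never distilled, and kept away from acid and chlorinated solvents while NaN3 is present.

Remark on geometry: the Z descriptor of 6 corresponds to azide cis to the aryl group and ester trans to it. This is the thermodynamic condensation product and the geometry the ring closure needs.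

## Route

Step 1
Reactants: 1 methyl bromoacetate; 2 sodium azide
Product: 3 methyl azidoacetate
Conditions: NaN3 (1.1 equiv), DMSO, 20 °C; H2O/MTBE work-up, kept as assayed MTBE solution
Reagents that add atoms: none
Why: SN2 displacement of a primary bromide activated by the adjacent ester carbonyl, with azide as a strong nucleophile in a dipolar aprotic solvent; complete conversion should leave no alkylating agent for the next step.

Step 2
Reactants: 3 methyl azidoacetate; 4 3,5-dibromobenzaldehyde
Product: 6 methyl (Z)-2-azido-3-(3,5-dibromophenyl)acrylate, via azido aldol adduct 5 (not isolated)
Conditions: 3 (3 equiv), NaOMe (3 equiv), MeOH/THF, −10 to 0 °C; poured onto ice-water, filtered, dried cold in the dark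
Reagents that add atoms: none
Why: Knoevenagel-type aldol condensation (first stage of the Hemetsberger–Knittel sequence): the azidoacetate enolate adds to the electron-poor aldehyde to give alkoxide 5, which loses hydroxide by E1cB elimination. The Z alkene, with the aryl group trans to the ester, should form as the less strained and conjugated isomer. The low temperature and the excess of 3 offset base-induced decomposition of the azido ester.

Step 3
Reactants: 6 methyl (Z)-2-azido-3-(3,5-dibromophenyl)acrylate
Product: 8 methyl 5,7-dibromo-1H-indole-2-carboxylate, via 2H-azirine ester 7 (not isolated)
Conditions: xylenes, 140 °C, slow addition of 6 as a dilute solution (final about 0.05 M), N2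
Reagents that add atoms: none
Why: Hemetsberger indole synthesis, a vinyl nitrene C–H amination of an arene. Heating expels N2 from the vinyl azide to give a vinyl nitrene that equilibrates with 2H-azirine 7 by reversible N–C bond formation and cleavage. The nitrene nitrogen then bonds to an ortho carbon of the aryl group in a five-atom, six-electron (1,5) electrocyclisation across N, the two alkene carbons, the ipso carbon and the ortho carbon, which closes the pyrrole ring as its only ring closure and forms N1–C7a. A hydrogen shift from C7a to nitrogen restores the benzene ring and gives the 1H-indole. No stereocentre is created, and the only stereochemical requirement is the Z geometry of 6, which holds nitrogen on the aryl side. The selectivity needed is between the two ortho C–H positions, and the mirror symmetry of the 3,5-dibromophenyl group makes both lead to the same 5,7-dibromo product. No metal, base or reductant is present, so both C–Br bonds should survive. Slow addition into hot solvent keeps the azide concentration low, which controls gas evolution and favours the unimolecular closure over dimerisation of 7.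

Step 4
Reactants: 8 methyl 5,7-dibromo-1H-indole-2-carboxylate
Product: 9 5,7-dibromo-1H-indole-2-carboxylic acid
Conditions: LiOH·H2O (3 equiv), THF/MeOH/H2O, 40 °C; then 1 M HCl to pH 2, filtered
Reagents that add atoms: lithium hydroxide, [Li+].[OH-]
Why: Ester saponification by acyl substitution; the aryl bromides carry no activating group for nucleophilic aromatic substitution and should be inert to hydroxide at this temperature.

Step 5
Reactants: 9 5,7-dibromo-1H-indole-2-carboxylic acid
Product: 10 5,7-dibromo-1H-indole
Conditions: Ag2CO3 (10 mol%), AcOH (5 mol%), DMSO, 120 °C
Reagents that add atoms: none
Why: Ag2CO3-catalysed protodecarboxylation of a heteroaromatic acid whose carboxyl sits next to the ring heteroatom: the silver carboxylate extrudes CO2 to a C2–silver species that is protonated by acetic acid. Monovalent silver does not insert into aryl C–Br bonds, and the temperature is far below that of a copper/quinoline melt.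

Step 6
Reactants: 10 5,7-dibromo-1H-indole
Product: 11 3,5,7-tribromo-1H-indole
Conditions: NBS (1.0 equiv), DMF, 0 °C, dark; aq. Na2S2O3/NaHCO3 work-up, stored cold in the dark
Reagents that add atoms: N-bromosuccinimide, O=C1CCC(=O)N1Br
Why: Electrophilic aromatic substitution at C3, the enamine-like carbon of the pyrrole ring, through a 3H-indolium intermediate that loses the C3 proton. The two ring bromines deactivate the benzene ring, and one equivalent of reagent at 0 °C without acid should prevent a second substitution at C2.

## Compound list

1 | methyl bromoacetate | COC(=O)CBr | starting material
2 | sodium azide | [Na+].[N-]=[N+]=[N-] | starting material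
3 | methyl azidoacetate | COC(=O)CN=[N+]=[N-] | intermediate
4 | 3,5-dibromobenzaldehyde | O=Cc1cc(Br)cc(Br)c1 | starting material
5 | methyl 2-azido-3-(3,5-dibromophenyl)-3-hydroxypropanoate (mixture of racemic diastereomers, formed as its sodium alkoxide, not isolated) | COC(=O)C(N=[N+]=[N-])C(O)c1cc(Br)cc(Br)c1 | intermediate
6 | methyl (Z)-2-azido-3-(3,5-dibromophenyl)acrylate | COC(=O)/C(N=[N+]=[N-])=C/c1cc(Br)cc(Br)c1 | intermediate
7 | methyl 2-(3,5-dibromophenyl)-2H-azirine-3-carboxylate (racemic, not isolated) | COC(=O)C1=NC1c1cc(Br)cc(Br)c1 | intermediate
8 | methyl 5,7-dibromo-1H-indole-2-carboxylate | COC(=O)c1cc2cc(Br)cc(Br)c2[nH]1 | intermediate
9 | 5,7-dibromo-1H-indole-2-carboxylic acid | OC(=O)c1cc2cc(Br)cc(Br)c2[nH]1 | intermediate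
10 | 5,7-dibromo-1H-indole | Brc1cc(Br)c2[nH]ccc2c1 | intermediate
11 | 3,5,7-tribromo-1H-indole | Brc1cc(Br)c2[nH]cc(Br)c2c1 | target

## Step count and least certain steps

Total step count: 6. Longest linear sequence: 6 steps, from 1 through 3, 6, 8, 9 and 10 to 11; aldehyde 4 enters at step 2.

Step 3 (key step). The most likely failure is bimolecular consumption of the azirine 7 or of the nitrene (dimerisation, oligomerisation to tar) in competition with the ring closure. The closure must engage a deactivated ring at an ortho carbon that has a bromine-bearing neighbour. The fallback changes from an uncatalysed thermal nitrene to a metal-nitrenoid pathway. It sets out from 6 and treats it with Rh2(O2CC3F7)4 (dirhodium tetrakis(heptafluorobutyrate), divalent rhodium, a few mol%) in toluene at 40–60 °C. The azide should then lose N2 at the metal, and the rhodium-bound nitrogen should aminate the ortho position at a temperature where 7 does not accumulate. It comes back to the route at 8 and makes no new compound.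

Step 2. The most likely failure is base-induced decomposition of 3 outrunning the slow elimination, so that the reaction stalls at the adduct stage or gives little alkene. The fallback separates addition from elimination. It sets out from 3 and 4 and runs the aldol addition at −30 °C with NaOMe in MeOH/THF. Quenching with aqueous NH4Cl allows the hydroxy azide 5 to be isolated. This is treated with MsCl and Et3N in THF at 0 to 20 °C to give methyl 2-azido-3-(3,5-dibromophenyl)-3-(methylsulfonyloxy)propanoate F1, which should eliminate in the same flask under the amine base. It comes back to the route at 6.

Step 5. The most likely failure is sluggish CO2 extrusion. The C2 carboxylate has no ortho substituent to twist it out of conjugation, so the temperature needed may rise to where debromination or decomposition of the indole sets in. The fallback changes the order of events so that an ortho bromine assists the extrusion, at the price of carrying the C3–Br bond through two more operations. It sets out from 8, which is brominated at C3 with NBS in DMF at 20 °C to give methyl 3,5,7-tribromo-1H-indole-2-carboxylate F2. Saponification with LiOH in THF/MeOH/H2O gives 3,5,7-tribromo-1H-indole-2-carboxylic acid F3. Protodecarboxylation with Ag2CO3 and AcOH in DMSO at the lowest effective temperature (80–100 °C), in the dark, should then be easier because of the bromine ortho to the carboxylate. It comes back to the route at 11.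

Step 6. The most likely failures are a second bromination at C2, oxidative degradation of the electron-rich ring, and acid- or light-induced decomposition of the product during purification. The fallback brominates a carbamate-protected indole, which reacts more slowly and gives a stable product, and releases the free indole only at the end under mild base. It sets out from 10, which is acylated with Boc2O and catalytic DMAP in MeCN to give tert-butyl 5,7-dibromo-1H-indole-1-carboxylate F4. Bromination with NBS in DMF at 20 °C gives tert-butyl 3,5,7-tribromo-1H-indole-1-carboxylate F5, which can be purified without special care. Methanolysis with K2CO3 in MeOH at 20 °C should cleave the carbamate of this electron-poor indole. It comes back to the route at 11.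

## Further compounds

F0 | step 3 | none | none
F1 | step 2 | methyl 2-azido-3-(3,5-dibromophenyl)-3-(methylsulfonyloxy)propanoate (mixture of racemic diastereomers) | COC(=O)C(N=[N+]=[N-])C(OS(C)(=O)=O)c1cc(Br)cc(Br)c1
F2 | step 5 | methyl 3,5,7-tribromo-1H-indole-2-carboxylate | COC(=O)c1[nH]c2c(Br)cc(Br)cc2c1Br
F3 | step 5 | 3,5,7-tribromo-1H-indole-2-carboxylic acid | OC(=O)c1[nH]c2c(Br)cc(Br)cc2c1Br
F4 | step 6 | tert-butyl 5,7-dibromo-1H-indole-1-carboxylate | CC(C)(C)OC(=O)n1ccc2cc(Br)cc(Br)c21
F5 | step 6 | tert-butyl 3,5,7-tribromo-1H-indole-1-carboxylate | CC(C)(C)OC(=O)n1cc(Br)c2cc(Br)cc(Br)c21
A1 | alternative 1 | tert-butyl cis-5,7-dibromo-2,3,3a,7a-tetrahydro-1H-indole-1-carboxylate (racemic, one enantiomer drawn) | CC(C)(C)OC(=O)N1CC[C@@H]2C=C(Br)C=C(Br)[C@H]12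
A2 | alternative 1 | 3,5-dibromo-2H-pyran-2-one | O=c1occ(Br)cc1Br
A3 | alternative 1 | tert-butyl 2,3-dihydro-1H-pyrrole-1-carboxylate | CC(C)(C)OC(=O)N1CCC=C1
A4 | alternative 2 | 3,5,7-tribromo-2-(trimethylsilyl)-1H-indole | C[Si](C)(C)c1[nH]c2c(Br)cc(Br)cc2c1Br
A5 | alternative 2 | 2,4-dibromo-6-((trimethylsilyl)ethynyl)aniline | C[Si](C)(C)C#Cc1cc(Br)cc(Br)c1N
A6 | alternative 2 | 2,4-dibromo-6-iodoaniline | Nc1c(Br)cc(Br)cc1I
A7 | alternative 3 | methyl 5,7-dibromoindoline-1-carboxylate | COC(=O)N1CCc2cc(Br)cc(Br)c21
A8 | alternative 3 | methyl but-3-yn-1-yl(4,6-dibromopyridazin-3-yl)carbamate | COC(=O)N(CCC#C)c1nnc(Br)cc1Br
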